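**Retrosynthetic overview**
1. Numbering: ring A is the resorcinol ring (C1 styryl, C2 benzyl, C3 OH, C4 H, C5 OH, C6 H). C7=C8 is the stilbene alkene (C7 on ring A, C8 on guaiacyl ring B). Ring C is the catechol ring of the benzyl group.
2. Feature used: the ring bond C1=C6 and the alkene C7=C8 together form a 1,3-diene C6=C1–C7=C8, the bond pattern an enyne metathesis leaves behind. Cutting C1=C6 and C7=C8 and rejoining C1≡C7 and C6=C8 leads back to the open-chain 1,7-enyne 17.
3. Ring order: rings B and C are bought. Ring A is the only ring made (step 12), first as a cyclohexene with C3 and C5 as protected carbinols, and it becomes aromatic when both carbinols are oxidised and the ene-dione enolises.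
4. Enyne 17 comes from three carbonyl additions: C4–C5 (acetate aldol on protected coniferaldehyde), C1–C2 (ethynyl Grignard on the arylacetaldehyde from 3,4-dihydroxyphenylacetic acid) and C2–C3 (allenylzinc from mesylate 14 plus aldehyde 7).
5. The phenols of rings B and C travel as MOM ethers and are freed last with acid.

Key step: step 12

Assumption: C2, C3 and C5 all end as sp2 carbons of ring A, so every chiral compound is carried as a racemate and, from 16 on, as a diastereomer mixture; names and SMILES show one enantiomer of the 2,3-anti-3,5-syn isomer as representative.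

**Fragment 1 (C3–C6, C8, ring B)**

Step 1
Reactants: 1 coniferaldehyde
Product: 2 (E)-3-[3-methoxy-4-(methoxymethoxy)phenyl]prop-2-enal
Conditions: MOMCl, iPr2NEt, CH2Cl2, 0 °C to rt
Reagents that add atoms: chloromethyl methyl ether (MOMCl), COCCl
Why: Williamson-type O-alkylation of the phenol masks the only acidic proton of ring B with an acetal that withstands enolates, hydrides, organozinc reagents, fluoride and hypervalent iodine and that leaves in acid at the end.

Step 2
Reactants: 2 (E)-3-[3-methoxy-4-(methoxymethoxy)phenyl]prop-2-enal; 3 ethyl acetate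
Product: 5 ethyl (3S,4E)-3-hydroxy-5-[3-methoxy-4-(methoxymethoxy)phenyl]pent-4-enoate (racemic), via ethyl acetate lithium enolate 4 (not isolated)
Conditions: LiN(iPr)2, 3, THF, −78 °C; then 2, −78 °C
Reagents that add atoms: ethyl acetate 3, CCOC(C)=O
Why: Acetate aldol addition, in which the hard lithium enolate 4 adds 1,2 to the enal at low temperature, forms C4–C5 and gives the C5 carbinol as a racemate, which is acceptable because C5 becomes a phenol carbon.

Step 3
Reactants: 5 ethyl (3S,4E)-3-hydroxy-5-arylpent-4-enoate
Product: 6 ethyl (3S,4E)-3-(tert-butyldimethylsilyloxy)-5-[3-methoxy-4-(methoxymethoxy)phenyl]pent-4-enoate (racemic)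
Conditions: TBSCl, imidazole, DMF, rt
Reagents that add atoms: tert-butyldimethylsilyl chloride (TBSCl), CC(C)(C)[Si](C)(C)Cl
Why: Imidazole-promoted silylation of a secondary allylic alcohol leaves C5 untouched and blocks retro-aldol cleavage and ionisation of the electron-rich cinnamyl alcohol.

Step 4
Reactants: 6 silyloxy ester
Product: 7 (3S,4E)-3-(tert-butyldimethylsilyloxy)-5-[3-methoxy-4-(methoxymethoxy)phenyl]pent-4-enal (racemic)
Conditions: iBu2AlH (1.1 equiv), CH2Cl2, −78 °C
Reagents that add atoms: none
Why: Partial ester reduction, in which the aluminium hemiacetal persists at −78 °C until work-up, so the β-silyloxy aldehyde should be released without over-reduction or β-elimination.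

**Fragment 2 (C7, C1, C2, benzyl, ring C)**

Step 5
Reactants: 8 3,4-dihydroxyphenylacetic acid
Product: 9 methyl 2-(3,4-dihydroxyphenyl)acetate
Conditions: MeOH, H2SO4 (cat.), reflux
Reagents that add atoms: methanol, CO
Why: Fischer esterification driven by methanol as solvent, to which the catechol is inert.

Step 6
Reactants: 9 methyl 2-(3,4-dihydroxyphenyl)acetate
Product: 10 methyl 2-[3,4-bis(methoxymethoxy)phenyl]acetate
Conditions: MOMCl (2.5 equiv), iPr2NEt, CH2Cl2, 0 °C to rt
Reagents that add atoms: chloromethyl methyl ether (MOMCl), COCCl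
Why: Double Williamson-type O-alkylation of the catechol under an amine base too weak to enolise the arylacetate.

Step 7
Reactants: 10 methyl 2-[3,4-bis(methoxymethoxy)phenyl]acetate
Product: 11 2-[3,4-bis(methoxymethoxy)phenyl]acetaldehyde
Conditions: iBu2AlH (1.1 equiv), toluene, −78 °C
Reagents that add atoms: none
Why: Partial ester reduction as in step 4, with the enolisable arylacetaldehyde taken on directly without storage.

Step 8
Reactants: 11 2-[3,4-bis(methoxymethoxy)phenyl]acetaldehyde; 12 ethynylmagnesium bromide
Product: 13 (2R)-1-[3,4-bis(methoxymethoxy)phenyl]but-3-yn-2-ol (racemic)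
Conditions: HC≡CMgBr, THF, −78 to 0 °C
Reagents that add atoms: ethynylmagnesium bromide 12, C#C[Mg]Br
Why: Grignard 1,2-addition of a weakly basic acetylide, which adds faster than it enolises the aldehyde, forms C1–C2 and gives the C2 carbinol as a racemate.

Step 9
Reactants: 13 propargylic alcohol
Product: 14 (2R)-1-[3,4-bis(methoxymethoxy)phenyl]but-3-yn-2-yl methanesulfonate (racemic)
Conditions: MsCl, Et3N, CH2Cl2, −78 to 0 °C
Reagents that add atoms: methanesulfonyl chloride, CS(=O)(=O)Cl
Why: O-sulfonylation at low temperature proceeds with retention at C2 and installs the leaving group for the SN2' metalation without elimination toward the benzylic position.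

**Union and ring A**

Step 10
Reactants: 7 β-silyloxy aldehyde; 14 propargylic mesylate
Product: 16 (1E,3S,5R,6S)-6-[3,4-bis(methoxymethoxy)benzyl]-3-(tert-butyldimethylsilyloxy)-1-[3-methoxy-4-(methoxymethoxy)phenyl]oct-1-en-7-yn-5-ol, via allenylzinc mesylate 15 (not isolated)
Conditions: Pd(OAc)2 (5 mol %), PPh3 (5 mol %), Et2Zn (3 equiv), THF, −78 to −20 °C
Reagents that add atoms: none
Why: Marshall propargylation, in which zerovalent palladium (from Pd(OAc)2, PPh3 and Et2Zn) displaces the mesylate in an anti SN2' sense, Et2Zn turns the allenylpalladium into allenylzinc 15, and 15 adds to aldehyde 7 at its benzyl-bearing terminus through a closed six-membered SE2' transition state that forms C2–C3, restores the terminal alkyne and sets C2/C3 anti, whereas induction from C5 should be weak, which does not matter because C2, C3 and C5 are all erased in step 14.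

Step 11
Reactants: 16 homopropargylic alcohol
Product: 17 (1E,3S,5R,6S)-6-[3,4-bis(methoxymethoxy)benzyl]-3,5-bis(tert-butyldimethylsilyloxy)-1-[3-methoxy-4-(methoxymethoxy)phenyl]oct-1-en-7-yne
Conditions: TBSCl, imidazole, DMAP (cat.), DMF, 40 °C
Reagents that add atoms: tert-butyldimethylsilyl chloride (TBSCl), CC(C)(C)[Si](C)(C)Cl
Why: Imidazole-promoted silylation of the C3 alcohol is chosen over a silyl triflate so that the aryl MOM ethers and the ionisable cinnamyl silyl ether never meet a strong Lewis acid.

Step 12
Reactants: 17 acyclic 1,7-enyne bis(silyl ether)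
Product: 18 (3S,5R,6S)-6-[3,4-bis(methoxymethoxy)benzyl]-3,5-bis(tert-butyldimethylsilyloxy)-1-{(E)-2-[3-methoxy-4-(methoxymethoxy)phenyl]ethenyl}cyclohex-1-ene
Conditions: RuCl2(=CHPh)(PCy3)(SIMes) (second-generation Grubbs catalyst, 10 mol % in two portions), degassed toluene (0.01 M), Ar (ethylene excluded), 80 °C
Reagents that add atoms: none
Why: Ring-closing enyne metathesis; the closest known cases are the closure of 1,7-enynes to 1-vinylcyclohexenes and of enynes with a 1,2-disubstituted alkene, whose substituent ends up on the diene terminus. The ruthenium arylmethylidene adds to the terminal alkyne with its carbene carbon (C8) on the unhindered C7, the ruthenacyclobutene-like adduct opens to the C7=C8 bond and a carbene on C1, and this carbene undergoes metathesis with the tethered C6=C8 alkene, which forms C1=C6 and releases Ru=C8HAr for the next molecule. The other order of events (Ru=C6 alkylidene first, closure onto C1, then capping of the C7 vinylcarbene by the styrenyl alkene of a second molecule) converges on the same product, so the outcome does not depend on which cycle runs. Ring A closes in the exo mode, with C1 inside and C7 outside the ring, because for a 1,7-enyne the six-membered closure is much faster than the seven-membered endo one. No stereocentre is formed and C2, C3 and C5 are not touched. The step needs C7 to be capped by C8 and not by CH2, secured by the lack of any terminal alkene and by exclusion of ethylene, and it needs E geometry at C7=C8, favoured by conjugation of the aryl diene and by equilibration through reversible metathesis with this catalyst.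

Step 13
Reactants: 18 styrylcyclohexene bis(silyl ether)
Product: 19 (1R,3S,6S)-6-[3,4-bis(methoxymethoxy)benzyl]-5-{(E)-2-[3-methoxy-4-(methoxymethoxy)phenyl]ethenyl}cyclohex-4-ene-1,3-diol
Conditions: Bu4NF, THF, 0 °C to rt
Reagents that add atoms: none
Why: Fluoride-induced Si–O cleavage, driven by the strong Si–F bond, runs in a non-acidic medium that spares the MOM ethers and the acid-labile dienylic C5 alcohol.

Step 14
Reactants: 19 cyclohexenediol
Product: 21 4-[3,4-bis(methoxymethoxy)benzyl]-5-{(E)-2-[3-methoxy-4-(methoxymethoxy)phenyl]ethenyl}benzene-1,3-diol, via ene-dione 20 (not isolated)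
Conditions: Dess–Martin periodinane (2.2 equiv), NaHCO3, CH2Cl2, 0 °C
Reagents that add atoms: none
Why: Dess–Martin oxidation of both secondary alcohols, a method known to take β-hydroxy ketones to 1,3-diketones, should give ene-dione 20, a keto tautomer of the resorcinol whose C2–H and C4–H2 are doubly activated, so enolisation to aromatic ring A follows spontaneously and erases C2, C3 and C5.

Step 15
Reactants: 21 tris-MOM ether of the target
Product: 22 gnetupendin B, 4-(3,4-dihydroxybenzyl)-5-[(E)-2-(4-hydroxy-3-methoxyphenyl)ethenyl]benzene-1,3-diol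
Conditions: HCl (3 M aq, cat.), MeOH, 45 °C, Ar
Reagents that add atoms: none
Why: Acid-catalysed acetal exchange cleaves the three MOM ethers while the large excess of methanol takes up the formaldehyde unit and keeps it from alkylating the resorcinol, and the aryl methyl ether and the E-alkene are stable to these conditions.

**Compound list**
1 | coniferaldehyde | COc1cc(/C=C/C=O)ccc1O | starting material
2 | (E)-3-[3-methoxy-4-(methoxymethoxy)phenyl]prop-2-enal | COCOc1ccc(/C=C/C=O)cc1OC | intermediate
3 | ethyl acetate | CCOC(C)=O | starting material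
4 | ethyl acetate lithium enolate (not isolated) | [Li]OC(=C)OCC | intermediate
5 | ethyl (3S,4E)-3-hydroxy-5-[3-methoxy-4-(methoxymethoxy)phenyl]pent-4-enoate (racemic, one enantiomer drawn) | CCOC(=O)C[C@H](O)/C=C/c1ccc(OCOC)c(OC)c1 | intermediate
6 | ethyl (3S,4E)-3-(tert-butyldimethylsilyloxy)-5-[3-methoxy-4-(methoxymethoxy)phenyl]pent-4-enoate (racemic) | CCOC(=O)C[C@H](O[Si](C)(C)C(C)(C)C)/C=C/c1ccc(OCOC)c(OC)c1 | intermediate
7 | (3S,4E)-3-(tert-butyldimethylsilyloxy)-5-[3-methoxy-4-(methoxymethoxy)phenyl]pent-4-enal (racemic) | O=CC[C@H](O[Si](C)(C)C(C)(C)C)/C=C/c1ccc(OCOC)c(OC)c1 | intermediate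
8 | 3,4-dihydroxyphenylacetic acid | OC(=O)Cc1ccc(O)c(O)c1 | starting material
9 | methyl 2-(3,4-dihydroxyphenyl)acetate | COC(=O)Cc1ccc(O)c(O)c1 | intermediate
10 | methyl 2-[3,4-bis(methoxymethoxy)phenyl]acetate | COC(=O)Cc1ccc(OCOC)c(OCOC)c1 | intermediate
11 | 2-[3,4-bis(methoxymethoxy)phenyl]acetaldehyde | O=CCc1ccc(OCOC)c(OCOC)c1 | intermediate
12 | ethynylmagnesium bromide | C#C[Mg]Br | starting material
13 | (2R)-1-[3,4-bis(methoxymethoxy)phenyl]but-3-yn-2-ol (racemic, one enantiomer drawn) | C#C[C@@H](Cc1ccc(OCOC)c(OCOC)c1)O | intermediate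
14 | (2R)-1-[3,4-bis(methoxymethoxy)phenyl]but-3-yn-2-yl methanesulfonate (racemic) | C#C[C@@H](Cc1ccc(OCOC)c(OCOC)c1)OS(C)(=O)=O | intermediate
15 | {4-[3,4-bis(methoxymethoxy)phenyl]buta-1,2-dienyl}zinc methanesulfonate (racemic, axial chirality not drawn, not isolated) | CS(=O)(=O)O[Zn]C=C=CCc1ccc(OCOC)c(OCOC)c1 | intermediate
16 | (1E,3S,5R,6S)-6-[3,4-bis(methoxymethoxy)benzyl]-3-(tert-butyldimethylsilyloxy)-1-[3-methoxy-4-(methoxymethoxy)phenyl]oct-1-en-7-yn-5-ol (racemic, representative diastereomer) | C#C[C@H](Cc1ccc(OCOC)c(OCOC)c1)[C@H](O)C[C@H](O[Si](C)(C)C(C)(C)C)/C=C/c1ccc(OCOC)c(OC)c1 | intermediate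
17 | (1E,3S,5R,6S)-6-[3,4-bis(methoxymethoxy)benzyl]-3,5-bis(tert-butyldimethylsilyloxy)-1-[3-methoxy-4-(methoxymethoxy)phenyl]oct-1-en-7-yne (key-step precursor) | C#C[C@H](Cc1ccc(OCOC)c(OCOC)c1)[C@H](O[Si](C)(C)C(C)(C)C)C[C@H](O[Si](C)(C)C(C)(C)C)/C=C/c1ccc(OCOC)c(OC)c1 | intermediate
18 | (3S,5R,6S)-6-[3,4-bis(methoxymethoxy)benzyl]-3,5-bis(tert-butyldimethylsilyloxy)-1-{(E)-2-[3-methoxy-4-(methoxymethoxy)phenyl]ethenyl}cyclohex-1-ene (key-step product) | COCOc1ccc(/C=C/C=2[C@H](Cc3ccc(OCOC)c(OCOC)c3)[C@H](O[Si](C)(C)C(C)(C)C)C[C@H](O[Si](C)(C)C(C)(C)C)C2)cc1OC | intermediate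
19 | (1R,3S,6S)-6-[3,4-bis(methoxymethoxy)benzyl]-5-{(E)-2-[3-methoxy-4-(methoxymethoxy)phenyl]ethenyl}cyclohex-4-ene-1,3-diol | COCOc1ccc(/C=C/C=2[C@H](Cc3ccc(OCOC)c(OCOC)c3)[C@H](O)C[C@H](O)C2)cc1OC | intermediate
20 | (6S)-6-[3,4-bis(methoxymethoxy)benzyl]-5-{(E)-2-[3-methoxy-4-(methoxymethoxy)phenyl]ethenyl}cyclohex-4-ene-1,3-dione (C2 labile, not isolated) | COCOc1ccc(/C=C/C2=CC(=O)CC(=O)[C@H]2Cc3ccc(OCOC)c(OCOC)c3)cc1OC | intermediate
21 | 4-[3,4-bis(methoxymethoxy)benzyl]-5-{(E)-2-[3-methoxy-4-(methoxymethoxy)phenyl]ethenyl}benzene-1,3-diol | COCOc1ccc(/C=C/c2cc(O)cc(O)c2Cc3ccc(OCOC)c(OCOC)c3)cc1OC | intermediate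
22 | gnetupendin B | COc1cc(/C=C/c2cc(O)cc(O)c2Cc2ccc(O)c(O)c2)ccc1O | target

**Count**
Total steps: 15. Longest linear sequence: 11 steps (8 to 22, steps 5–15).

**Steps most likely to fail**

1. Step 12. The hindered 1,2-disubstituted styrenyl alkene next to the C5 silyl ether may engage too slowly. Turnover would then stall, and alkyne oligomerisation, intermolecular enyne coupling and catalyst decay would take over. Control of E geometry at C7=C8 may also be incomplete, and the first turnover passes on the benzylidene of the precatalyst in place of C8.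
Fallback, setting out from 17: ring closure and styryl formation are separated. Under ethylene (1 atm, same catalyst, toluene, 60 °C) the fast methylidene carrier caps C7 with CH2 and the arylmethylidene leaves as a styrene. This should give the 1-ethenylcyclohexene bis(silyl ether) F1 and 2-methoxy-1-(methoxymethoxy)-4-vinylbenzene F2. The terminal vinyl group of F1 then undergoes cross metathesis with an excess of F2, more of which is available from commercial 2-methoxy-4-vinylphenol and MOMCl. The conditions are the second-generation Hoveyda–Grubbs catalyst RuCl2(=CH-C6H4-2-OiPr)(SIMes) in CH2Cl2 at 40 °C under an argon sweep. This reaction type is E-selective for styrenes, and the sequence comes back to the route at 18.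

2. Step 14. The hypervalent iodine reagent may go on to attack the activated C4 methylene of the 1,3-dione or the electron-rich resorcinol as soon as it forms. Dehydration at the β-hydroxy ketone stage would cost one ring oxygen.
Fallback, setting out from 19: the double oxidation is split into two chemoselective events with different oxidant classes. MnO2 (CH2Cl2, rt) oxidises only the dienylic C5 carbinol, at a stage where no phenol can arise, and should give the β-hydroxy dienone F3. The remaining C3 carbinol is then oxidised under Swern conditions ((COCl)2, DMSO, CH2Cl2, −78 °C; then Et3N), an established way from β-hydroxy ketones to 1,3-diketones. There the carbonyl group, and with it the phenol, appears only after the amine has been added and the activated sulfoxide is spent. Enolisation comes back to the route at 21.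

3. Step 10. Several processes may erode the coupling:
- β-hydride elimination or protonolysis at the allenylpalladium or allenylzinc stage;
- ethyl transfer from Et2Zn to the aldehyde;
- loss of silanolate from the β-silyloxy aldehyde;
- attack through the wrong terminus of the allenyl/propargyl metal.

Fallback, setting out from 7: C2–C3 is made by an ester aldol and the alkyne is added afterwards. Methyl 3-[3,4-bis(methoxymethoxy)phenyl]propanoate F4 is made from commercial methyl 3-(3,4-dihydroxyphenyl)propanoate with MOMCl and iPr2NEt. It is deprotonated with LiN(iPr)2 in THF at −78 °C and added to 7 to give the β-hydroxy ester F5. Silylation (TBSCl, imidazole, DMF) should give the bis(silyl ether) ester F6, and iBu2AlH at −78 °C the α-branched aldehyde F7. Seyferth–Gilbert homologation with dimethyl (1-diazo-2-oxopropyl)phosphonate (K2CO3, MeOH, Ohira–Bestmann conditions) turns the formyl carbon into C1 and adds C7. This comes back to the route at 17.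

**Further compounds**
F1 | step 12 | (3S,5R,6S)-6-[3,4-bis(methoxymethoxy)benzyl]-3,5-bis(tert-butyldimethylsilyloxy)-1-ethenylcyclohex-1-ene | C=CC=1[C@H](Cc2ccc(OCOC)c(OCOC)c2)[C@H](O[Si](C)(C)C(C)(C)C)C[C@H](O[Si](C)(C)C(C)(C)C)C1
F2 | step 12 | 2-methoxy-1-(methoxymethoxy)-4-vinylbenzene | C=Cc1ccc(OCOC)c(OC)c1
F3 | step 14 | (4S,5R)-4-[3,4-bis(methoxymethoxy)benzyl]-5-hydroxy-3-{(E)-2-[3-methoxy-4-(methoxymethoxy)phenyl]ethenyl}cyclohex-2-en-1-one | COCOc1ccc(/C=C/C2=CC(=O)C[C@@H](O)[C@H]2Cc3ccc(OCOC)c(OCOC)c3)cc1OC
F4 | step 10 | methyl 3-[3,4-bis(methoxymethoxy)phenyl]propanoate | COC(=O)CCc1ccc(OCOC)c(OCOC)c1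
F5 | step 10 | methyl (6E)-2-[3,4-bis(methoxymethoxy)benzyl]-5-(tert-butyldimethylsilyloxy)-3-hydroxy-7-[3-methoxy-4-(methoxymethoxy)phenyl]hept-6-enoate (representative diastereomer) | COC(=O)[C@H](Cc1ccc(OCOC)c(OCOC)c1)[C@H](O)C[C@H](O[Si](C)(C)C(C)(C)C)/C=C/c1ccc(OCOC)c(OC)c1
F6 | step 10 | methyl (6E)-2-[3,4-bis(methoxymethoxy)benzyl]-3,5-bis(tert-butyldimethylsilyloxy)-7-[3-methoxy-4-(methoxymethoxy)phenyl]hept-6-enoate | COC(=O)[C@H](Cc1ccc(OCOC)c(OCOC)c1)[C@H](O[Si](C)(C)C(C)(C)C)C[C@H](O[Si](C)(C)C(C)(C)C)/C=C/c1ccc(OCOC)c(OC)c1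
F7 | step 10 | (6E)-2-[3,4-bis(methoxymethoxy)benzyl]-3,5-bis(tert-butyldimethylsilyloxy)-7-[3-methoxy-4-(methoxymethoxy)phenyl]hept-6-enal | O=C[C@H](Cc1ccc(OCOC)c(OCOC)c1)[C@H](O[Si](C)(C)C(C)(C)C)C[C@H](O[Si](C)(C)C(C)(C)C)/C=C/c1ccc(OCOC)c(OC)c1
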